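The route rests on disconnecting the bond between the benzoyl carbonyl carbon and C1 of the phloroglucinol ring (ring A). The key step exploits that C1 is the last hydrogen-bearing carbon of ring A and lies between the oxygens on C2 and C6: in precursor 7, a pentasubstituted benzene already carrying both prenyl groups, the C6 methoxy and C2 methoxymethoxy groups direct metalation to C1, and the aryllithium is acylated once by the Weinreb amide of benzoic acid. One operation thus completes the hexasubstituted benzophenone with full regiocontrol. Precursor 7 arises from 5-methoxyresorcinol by two earlier metalation–prenylation rounds; mild acid finally frees the phenols.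

Key step: step 4

Remark: the target has no stereocentre and no stereogenic double bond; ring A is numbered as in the target for all compounds (C1 benzoyl-bearing, C2 and C4 oxygen-bearing, C3 and C5 prenyl-bearing, C6 methoxy-bearing), and prenyl means 3-methylbut-2-en-1-yl.

Step 1
Reactants: 1 5-methoxyresorcinol (5-methoxybenzene-1,3-diol)
Product: 3 1-methoxy-3,5-bis(methoxymethoxy)benzene, via disodium bis-phenoxide 2 (not isolated)
Conditions: NaH (2.4 equiv), DMF, 0 °C; then MOMCl (2.4 equiv), 0 °C to rt
Reagents that add atoms: chloromethyl methyl ether (MOMCl), COCCl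
Why: Williamson-type O-alkylation of the bis-phenoxide with the reactive alpha-chloro ether should give the bis(methoxymethyl) ether, whose acetal groups serve first as ortho-directing groups and later as acid-labile phenol protection.

Step 2
Reactants: 3 1-methoxy-3,5-bis(methoxymethoxy)benzene
Product: 5 5-methoxy-1,3-bis(methoxymethoxy)-2-(3-methylbut-2-en-1-yl)benzene, via aryllithium 4 (not isolated)
Conditions: n-BuLi (1.1 equiv), TMEDA, THF, 0 °C; then CuI (10 mol%), prenyl bromide (1.2 equiv), −78 °C to rt
Reagents that add atoms: prenyl bromide (1-bromo-3-methylbut-2-ene), CC(C)=CCBr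
Why: Directed ortho-metalation should occur at C3 of ring A, between the two methoxymethoxy groups (the stronger pair of directing groups), and the aryl anion is alkylated at the primary carbon of prenyl bromide (SN2); any minor metalation at C5 would give an isomer that converges on 7 in step 3.

Step 3
Reactants: 5 5-methoxy-1,3-bis(methoxymethoxy)-2-(3-methylbut-2-en-1-yl)benzene
Product: 7 1-methoxy-3,5-bis(methoxymethoxy)-2,4-bis(3-methylbut-2-en-1-yl)benzene, via aryllithium 6 (not isolated)
Conditions: s-BuLi (1.2 equiv), TMEDA, THF, −78 °C; then CuI (10 mol%), prenyl bromide (1.3 equiv), −78 °C to rt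
Reagents that add atoms: prenyl bromide (1-bromo-3-methylbut-2-ene), CC(C)=CCBr
Why: Second directed ortho-metalation: the two remaining ring hydrogens of 5 (C1 and C5 of ring A) are equivalent by symmetry and each lies between a methoxymethoxy and the methoxy group, so one aryllithium should form and be prenylated as in step 2.

Step 4
Reactants: 7 1-methoxy-3,5-bis(methoxymethoxy)-2,4-bis(3-methylbut-2-en-1-yl)benzene; 8 N-methoxy-N-methylbenzamide
Product: 11 [2-methoxy-4,6-bis(methoxymethoxy)-3,5-bis(3-methylbut-2-en-1-yl)phenyl](phenyl)methanone, via aryllithium 9 (not isolated), via lithium hemiaminal alkoxide 10 (not isolated)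
Conditions: s-BuLi (1.2 equiv), TMEDA, THF, −78 °C; then 8 (1.5 equiv), −78 to 0 °C; then H2O, 0 °C
Reagents that add atoms: none
Why: s-BuLi/TMEDA should remove the only ring hydrogen of 7 (C1–H of ring A, flanked by the C6 methoxy oxygen and the C2 methoxymethoxy oxygen) by a coordination-assisted deprotonation, and aryllithium 9 then adds to the amide carbonyl of 8 to give the lithium-chelated tetrahedral adduct 10, which collapses to ketone 11 only on aqueous quench. The closest known reaction type is directed ortho-metalation of a 1,3-dioxygenated arene followed by the Weinreb ketone synthesis. No ring is closed and no stereocenter is formed. The step needs site selectivity for the ring C–H over the benzylic-allylic CH2 groups of the two prenyl chains, which the two flanking oxygen donors should secure by binding the base next to C1 at low temperature. It also needs single addition, which the stable five-membered N-methoxy chelate of 10 secures, so that the hexasubstituted benzophenone is formed in one operation with only one possible regiochemistry.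

Step 5
Reactants: 11 [2-methoxy-4,6-bis(methoxymethoxy)-3,5-bis(3-methylbut-2-en-1-yl)phenyl](phenyl)methanone
Product: 12 [2,4-dihydroxy-6-methoxy-3,5-bis(3-methylbut-2-en-1-yl)phenyl](phenyl)methanone
Conditions: conc. HCl (cat.), MeOH, rt, stopped at full conversion
Reagents that add atoms: none
Why: Acid-catalysed methanolysis (transacetalisation) of the two methoxymethyl acetals should free both phenols at room temperature, conditions mild enough that prenyl groups ortho to phenols are expected to survive.

Compound list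
1 | 5-methoxybenzene-1,3-diol (5-methoxyresorcinol) | COc1cc(O)cc(O)c1 | starting material
2 | disodium 5-methoxybenzene-1,3-bis(olate) | COc1cc([O-])cc([O-])c1.[Na+].[Na+] | intermediate
3 | 1-methoxy-3,5-bis(methoxymethoxy)benzene | COCOc1cc(OC)cc(OCOC)c1 | intermediate
4 | [4-methoxy-2,6-bis(methoxymethoxy)phenyl]lithium | [Li]c1c(OCOC)cc(OC)cc1OCOC | intermediate
5 | 5-methoxy-1,3-bis(methoxymethoxy)-2-(3-methylbut-2-en-1-yl)benzene | COCOc1cc(OC)cc(OCOC)c1CC=C(C)C | intermediate
6 | [6-methoxy-2,4-bis(methoxymethoxy)-3-(3-methylbut-2-en-1-yl)phenyl]lithium | COCOc1cc(OC)c([Li])c(OCOC)c1CC=C(C)C | intermediate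
7 | 1-methoxy-3,5-bis(methoxymethoxy)-2,4-bis(3-methylbut-2-en-1-yl)benzene | COc1cc(OCOC)c(CC=C(C)C)c(OCOC)c1CC=C(C)C | intermediate
8 | N-methoxy-N-methylbenzamide | CON(C)C(=O)c1ccccc1 | starting material
9 | [2-methoxy-4,6-bis(methoxymethoxy)-3,5-bis(3-methylbut-2-en-1-yl)phenyl]lithium | COc1c([Li])c(OCOC)c(CC=C(C)C)c(OCOC)c1CC=C(C)C | intermediate
10 | lithium [2-methoxy-4,6-bis(methoxymethoxy)-3,5-bis(3-methylbut-2-en-1-yl)phenyl][methoxy(methyl)amino](phenyl)methanolate | COc1c(C(O[Li])(N(C)OC)c2ccccc2)c(OCOC)c(CC=C(C)C)c(OCOC)c1CC=C(C)C | intermediate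
11 | [2-methoxy-4,6-bis(methoxymethoxy)-3,5-bis(3-methylbut-2-en-1-yl)phenyl](phenyl)methanone | COc1c(C(=O)c2ccccc2)c(OCOC)c(CC=C(C)C)c(OCOC)c1CC=C(C)C | intermediate
12 | [2,4-dihydroxy-6-methoxy-3,5-bis(3-methylbut-2-en-1-yl)phenyl](phenyl)methanone | COc1c(CC=C(C)C)c(O)c(CC=C(C)C)c(O)c1C(=O)c1ccccc1 | target

Total step count: 5
Longest linear sequence: 5 steps (1 to 3 to 5 to 7 to 11 to 12); fragment 8 is purchased.

Steps most likely to fail

1. Step 4 (key step). What may go wrong: deprotonation of a benzylic-allylic CH2 of a prenyl chain instead of the ring C1–H, slow metalation of the crowded arene, or base-induced fragmentation of the N-methoxy amide in place of carbonyl addition. Fallback, setting out from 7 and coming back at 12: the carbanion acylation is replaced by a metal-templated electrophilic acylation of the free resorcinol. Both methoxymethyl groups of 7 are removed first (conc. HCl cat., MeOH, rt) to give 5-methoxy-2,4-bis(3-methylbut-2-en-1-yl)benzene-1,3-diol F1. EtMgBr (2 equiv, Et2O, then solvent change to toluene) converts it into bis(bromomagnesium) 5-methoxy-2,4-bis(3-methylbut-2-en-1-yl)benzene-1,3-bis(olate) F2. Benzoyl chloride (toluene, rt) should then acylate F2 at the only free ring carbon, which is ortho to a magnesium phenolate (ortho-selective C-acylation of magnesium phenolates), giving 12 after cold dilute HCl work-up.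

2. Step 3. What may go wrong: attack of the hindered aryl nucleophile at the tertiary end of prenyl bromide (SN2′), lithium–bromine exchange that returns unalkylated arene, or sluggish alkylation next to two ortho substituents. Fallback, setting out from 5 and coming back at 7: the prenyl group is built in two stages from an allyl group. Aryllithium 6 (s-BuLi, TMEDA, THF, −78 °C) is trapped with allyl bromide, which has no regiochemical ambiguity, to give 1-methoxy-3,5-bis(methoxymethoxy)-4-(3-methylbut-2-en-1-yl)-2-(prop-2-en-1-yl)benzene F3. Olefin cross-metathesis of F3 with excess 2-methylbut-2-ene (second-generation Grubbs catalyst, CH2Cl2, 40 °C) should convert the allyl group into the prenyl group, giving 7; the prenyl group already present can only exchange degenerately.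

3. Step 5. What may go wrong: acid-catalysed addition of the freed ortho-hydroxyl groups to the prenyl double bonds (closure to 2,2-dimethylchromans) competing with acetal cleavage. Fallback, setting out from 1 and coming back at 12: the acid-labile acetals are replaced by fluoride-labile 2-(trimethylsilyl)ethoxymethyl (SEM) ethers, which direct metalation in the same way, and the same sequence is run on them.
- Bis-phenoxide 2 (from 1, NaH, DMF) and SEMCl should give 1-methoxy-3,5-bis{[2-(trimethylsilyl)ethoxy]methoxy}benzene F4.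
- n-BuLi/TMEDA gives (4-methoxy-2,6-bis{[2-(trimethylsilyl)ethoxy]methoxy}phenyl)lithium F5, and prenyl bromide (CuI cat.) gives 5-methoxy-2-(3-methylbut-2-en-1-yl)-1,3-bis{[2-(trimethylsilyl)ethoxy]methoxy}benzene F6.
- s-BuLi/TMEDA gives [6-methoxy-3-(3-methylbut-2-en-1-yl)-2,4-bis{[2-(trimethylsilyl)ethoxy]methoxy}phenyl]lithium F7, and prenyl bromide gives 1-methoxy-2,4-bis(3-methylbut-2-en-1-yl)-3,5-bis{[2-(trimethylsilyl)ethoxy]methoxy}benzene F8.
- s-BuLi/TMEDA gives [2-methoxy-3,5-bis(3-methylbut-2-en-1-yl)-4,6-bis{[2-(trimethylsilyl)ethoxy]methoxy}phenyl]lithium F9, which adds to 8 to give lithium [2-methoxy-3,5-bis(3-methylbut-2-en-1-yl)-4,6-bis{[2-(trimethylsilyl)ethoxy]methoxy}phenyl][methoxy(methyl)amino](phenyl)methanolate F10.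
- Aqueous quench of F10 gives [2-methoxy-3,5-bis(3-methylbut-2-en-1-yl)-4,6-bis{[2-(trimethylsilyl)ethoxy]methoxy}phenyl](phenyl)methanone F11.
- Bu4NF (THF/DMPU, 60 °C) should then remove both SEM groups by fluoride-induced fragmentation, with no acid present, to give 12 after aqueous work-up.

Further compounds
F1 | step 4 | 5-methoxy-2,4-bis(3-methylbut-2-en-1-yl)benzene-1,3-diol | COc1cc(O)c(CC=C(C)C)c(O)c1CC=C(C)C
F2 | step 4 | bis(bromomagnesium) 5-methoxy-2,4-bis(3-methylbut-2-en-1-yl)benzene-1,3-bis(olate) | COc1cc(O[Mg]Br)c(CC=C(C)C)c(O[Mg]Br)c1CC=C(C)C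
F3 | step 3 | 1-methoxy-3,5-bis(methoxymethoxy)-4-(3-methylbut-2-en-1-yl)-2-(prop-2-en-1-yl)benzene | COc1cc(OCOC)c(CC=C(C)C)c(OCOC)c1CC=C
F4 | step 5 | 1-methoxy-3,5-bis{[2-(trimethylsilyl)ethoxy]methoxy}benzene | COc1cc(OCOCC[Si](C)(C)C)cc(OCOCC[Si](C)(C)C)c1
F5 | step 5 | (4-methoxy-2,6-bis{[2-(trimethylsilyl)ethoxy]methoxy}phenyl)lithium | [Li]c1c(OCOCC[Si](C)(C)C)cc(OC)cc1OCOCC[Si](C)(C)C
F6 | step 5 | 5-methoxy-2-(3-methylbut-2-en-1-yl)-1,3-bis{[2-(trimethylsilyl)ethoxy]methoxy}benzene | COc1cc(OCOCC[Si](C)(C)C)c(CC=C(C)C)c(OCOCC[Si](C)(C)C)c1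
F7 | step 5 | [6-methoxy-3-(3-methylbut-2-en-1-yl)-2,4-bis{[2-(trimethylsilyl)ethoxy]methoxy}phenyl]lithium | COc1cc(OCOCC[Si](C)(C)C)c(CC=C(C)C)c(OCOCC[Si](C)(C)C)c1[Li]
F8 | step 5 | 1-methoxy-2,4-bis(3-methylbut-2-en-1-yl)-3,5-bis{[2-(trimethylsilyl)ethoxy]methoxy}benzene | COc1cc(OCOCC[Si](C)(C)C)c(CC=C(C)C)c(OCOCC[Si](C)(C)C)c1CC=C(C)C
F9 | step 5 | [2-methoxy-3,5-bis(3-methylbut-2-en-1-yl)-4,6-bis{[2-(trimethylsilyl)ethoxy]methoxy}phenyl]lithium | COc1c([Li])c(OCOCC[Si](C)(C)C)c(CC=C(C)C)c(OCOCC[Si](C)(C)C)c1CC=C(C)C
F10 | step 5 | lithium [2-methoxy-3,5-bis(3-methylbut-2-en-1-yl)-4,6-bis{[2-(trimethylsilyl)ethoxy]methoxy}phenyl][methoxy(methyl)amino](phenyl)methanolate | COc1c(C(O[Li])(N(C)OC)c2ccccc2)c(OCOCC[Si](C)(C)C)c(CC=C(C)C)c(OCOCC[Si](C)(C)C)c1CC=C(C)C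
F11 | step 5 | [2-methoxy-3,5-bis(3-methylbut-2-en-1-yl)-4,6-bis{[2-(trimethylsilyl)ethoxy]methoxy}phenyl](phenyl)methanone | COc1c(C(=O)c2ccccc2)c(OCOCC[Si](C)(C)C)c(CC=C(C)C)c(OCOCC[Si](C)(C)C)c1CC=C(C)C
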